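**Retrosynthetic overview**

1. Ring labels: C1(OMe)=C2(aryl)–C3(spiro; oxirane O and C6H2)–C4(OMe)(aryl)–C5(=O). The plan rests on the C5 ketone lying between the two methoxy-bearing carbons C1 and C4, a masked 1,3-dimethoxy-2-oxyallyl cation. Beside it, C2–C3 carries an aryl group on C2 and oxygen plus C6 on C3, a masked enol ether of ArCH2–CO–CH2Cl.
2. Target 22 ⇐ resolution of racemate 21 ⇐ oxirane (O–C6 bond) by chlorohydrin closure ⇐ C1=C2 by dehydrogenation of cyclopentanone 16.
3. 16 ⇐ stepwise (3+2) annulation, C1–C2 then C3–C4, of siloxyallyl cation precursor 7 (C1–C5–C4) with chloroketone silyl enol ether 13 (C2–C3–C6).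
4. 7 ⇐ 4-hydroxyphenylglyoxylic acid 1 (ketal ester, Weinreb amide, MeOCH2Li, enol silylation); 13 ⇐ aryl bromide 8 + epichlorohydrin 9 (Grignard opening, oxidation, enol silylation).
5. Ring order: cyclopentanone first (step 9), oxirane last (step 12).

Key step: step 9

Remark: no chiral controller is used in the annulation, so 16–21 are racemic (names and SMILES show the enantiomer that leads to the target) and the absolute configuration is fixed by the resolution in step 13; TBS = tert-butyldimethylsilyl, TMS = trimethylsilyl, aryl = 4-(TBS-oxy)phenyl unless stated.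

**Step 1**
Reactants: 1 4-hydroxyphenylglyoxylic acid
Product: 2 methyl 2-(4-hydroxyphenyl)-2,2-dimethoxyacetate
Conditions: HC(OMe)3, MeOH, H2SO4 (cat.), reflux; then NaHCO3
Reagents that add atoms: methanol, CO; trimethyl orthoformate, COC(OC)OC
Why: Fischer esterification and dimethyl ketal formation run together because the orthoformate removes the water from both equilibria, and the neighbouring ester makes the ketal slow to hydrolyse on work-up.

**Step 2**
Reactants: 2 methyl 2-(4-hydroxyphenyl)-2,2-dimethoxyacetate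
Product: 3 methyl 2-[4-(tert-butyldimethylsilyloxy)phenyl]-2,2-dimethoxyacetate
Conditions: t-BuMe2SiCl, imidazole, DMF, rt
Reagents that add atoms: tert-butyldimethylsilyl chloride, CC(C)(C)[Si](C)(C)Cl
Why: Imidazole-promoted silylation of a phenol (Corey conditions) gives an aryl silyl ether that should tolerate the organometallic, Lewis acid and oxidation steps and is removed by fluoride at the end.

**Step 3**
Reactants: 3 methyl 2-[4-(tert-butyldimethylsilyloxy)phenyl]-2,2-dimethoxyacetate
Product: 4 2-[4-(tert-butyldimethylsilyloxy)phenyl]-N,2,2-trimethoxy-N-methylacetamide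
Conditions: MeNH(OMe)·HCl, i-PrMgCl, THF, −20 to 0 °C
Reagents that add atoms: N,O-dimethylhydroxylamine hydrochloride, CNOC.Cl
Why: Aminolysis of the ester by the chloromagnesium amide of N,O-dimethylhydroxylamine (Weinreb amide synthesis) should proceed because the two α-oxygen substituents activate the ester despite its hindrance.

**Step 4**
Reactants: 4 2-[4-(tert-butyldimethylsilyloxy)phenyl]-N,2,2-trimethoxy-N-methylacetamide
Product: 5 1-[4-(tert-butyldimethylsilyloxy)phenyl]-1,1,3-trimethoxypropan-2-one
Conditions: Bu3SnCH2OMe, n-BuLi, THF, −78 °C; then 4, −78 to −40 °C; aq. NH4Cl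
Reagents that add atoms: tributyl(methoxymethyl)stannane, CCCC[Sn](CCCC)(CCCC)COC
Why: Tin–lithium exchange gives methoxymethyllithium, which adds once to the Weinreb amide because the Li+-chelated tetrahedral intermediate survives until the quench (Weinreb ketone synthesis).

**Step 5**
Reactants: 5 1-[4-(tert-butyldimethylsilyloxy)phenyl]-1,1,3-trimethoxypropan-2-one
Product: 7 (Z)-1-[4-(tert-butyldimethylsilyloxy)phenyl]-1,1,3-trimethoxy-2-(trimethylsilyloxy)prop-2-ene, via lithium (Z)-enolate 6 (not isolated)
Conditions: LiN(SiMe3)2, THF, −78 °C; then Me3SiCl, −78 to 0 °C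
Reagents that add atoms: chlorotrimethylsilane, C[Si](C)(C)Cl
Why: The ketone can enolise only toward the methoxymethyl carbon, and chelation of Li+ between the enolate oxygen and the methoxy group should give the (Z)-enolate, which is trapped on oxygen (kinetic enolate silylation).

**Step 6**
Reactants: 8 (4-bromophenoxy)(tert-butyl)dimethylsilane; 9 epichlorohydrin (racemic)
Product: 11 1-[4-(tert-butyldimethylsilyloxy)phenyl]-3-chloropropan-2-ol (racemic), via arylmagnesium bromide 10 (not isolated)
Conditions: Mg, THF, reflux; then 9, CuBr·SMe2 (5 mol %), −40 to 0 °C; aq. NH4Cl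
Reagents that add atoms: none
Why: The aryl Grignard reagent opens epichlorohydrin at the unsubstituted oxirane carbon under CuBr·SMe2 catalysis (copper-catalysed epoxide opening) and leaves the chloride in place, the racemic carbinol centre being removed in step 7.

**Step 7**
Reactants: 11 1-[4-(tert-butyldimethylsilyloxy)phenyl]-3-chloropropan-2-ol
Product: 12 1-[4-(tert-butyldimethylsilyloxy)phenyl]-3-chloropropan-2-one
Conditions: Dess–Martin periodinane, CH2Cl2, 0 °C to rt
Reagents that add atoms: none
Why: Dess–Martin oxidation of the secondary alcohol is mild enough to give the chloromethyl benzyl ketone without touching the aryl silyl ether or the alkyl chloride.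

**Step 8**
Reactants: 12 1-[4-(tert-butyldimethylsilyloxy)phenyl]-3-chloropropan-2-one
Product: 13 (Z)-2-(tert-butyldimethylsilyloxy)-1-[4-(tert-butyldimethylsilyloxy)phenyl]-3-chloroprop-1-ene
Conditions: t-BuMe2SiOTf, i-Pr2NEt, CH2Cl2, −78 to 0 °C
Reagents that add atoms: tert-butyldimethylsilyl trifluoromethanesulfonate, CC(C)(C)[Si](C)(C)OS(=O)(=O)C(F)(F)F
Why: Soft enolisation with a silyl triflate and a hindered amine should give the thermodynamically favoured enol ether, conjugated with the aryl ring and (Z)-configured (aryl cis to the siloxy group), since the benzylic hydrogens are the more acidic and the hindered base does not alkylate at the chloride.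

**Step 9**
Reactants: 7 (Z)-1-[4-(tert-butyldimethylsilyloxy)phenyl]-1,1,3-trimethoxy-2-(trimethylsilyloxy)prop-2-ene; 13 (Z)-2-(tert-butyldimethylsilyloxy)-1-[4-(tert-butyldimethylsilyloxy)phenyl]-3-chloroprop-1-ene
Product: 16 racemic (2R,3S)-3-(chloromethyl)-2,5-dimethoxy-3-(tert-butyldimethylsilyloxy)-2,4-bis[4-(tert-butyldimethylsilyloxy)phenyl]cyclopentan-1-one (ring labels: C5 ketone; C3–OTBS cis to the C4 aryl group; C1 and C2 undefined), via siloxyallyl cation triflate 14 (not isolated), via C3 silyloxocarbenium triflate 15 (not isolated)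
Conditions: 7 (1.3 equiv), Me3SiOTf (20 mol %), 2,6-di-tert-butyl-4-methylpyridine (20 mol %), CH2Cl2, −78 to −40 °C; then Et3N, aq. NaHCO3
Reagents that add atoms: none
Why: Me3SiOTf removes one ketal methoxy group of 7 as MeOSiMe3 and gives the 1,3-dimethoxy-2-siloxyallyl cation 14, whose unsubstituted terminus C1 is attacked by the nucleophilic benzylic carbon of enol ether 13 (bond C1–C2); the TBS-oxocarbenium ion 15 formed at C3 is then captured by the C4=C5 trimethylsilyl enol ether in an intramolecular Mukaiyama aldol addition (bond C3–C4), and loss of Me3Si+ from the C5 oxygen returns the catalyst. The closest known reaction type is the stepwise (3+2) cyclopentanone annulation of heteroatom-stabilised 2-siloxyallyl cations with silyl enol ethers, joined here to the ionisation of α-keto acetal silyl enol ethers that is used to make alkoxy-siloxyallyl cations for (4+3) cycloadditions; the bond between the two fully substituted carbons C3 and C4 is an extension of these cases. The cyclopentanone closes in the 5-(enolendo)-exo-trig aldol mode that is normal for the second step of such annulations, and O-closure to a dihydrofuran is blocked because the C5 oxygen is silylated. The step needs C2 to bond to C1 and not to C4, which the contrast between the CH terminus and the fully substituted, aryl-bearing C4 terminus secures, and it needs closure to outrun loss of silicon from 15, which the slow-leaving TBS group favours. C1 and C2 are formed without control and are removed in step 11, whereas C3 and C4 are set relative to each other in the closure, expected to pass through the arrangement in which the C3 oxocarbenium oxygen is anti to the C4 methoxy oxygen (opposed C–O dipoles) and the larger CH2Cl group lies beside the small methoxy group instead of the aryl group, so that C3–O ends cis to the C4 aryl group. No chiral controller is present, so 16 is racemic.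

**Step 10**
Reactants: 16 racemic 3-(chloromethyl)-2,5-dimethoxy-3-(tert-butyldimethylsilyloxy)-2,4-bis[4-(tert-butyldimethylsilyloxy)phenyl]cyclopentan-1-one
Product: 18 trimethylsilyl enol ether of 16 (C5(OSiMe3)=C1(OMe); C3 and C4 as in 16; C2 undefined), via lithium enolate 17 (not isolated)
Conditions: LiN(SiMe3)2, THF, −78 °C; then Me3SiCl, −78 to 0 °C
Reagents that add atoms: chlorotrimethylsilane, C[Si](C)(C)Cl
Why: The ketone has a single α-hydrogen, at C1, because C4 is fully substituted, so deprotonation and O-silylation (enolate trapping) can give only the C5=C1 silyl enol ether, which also removes the undefined C1 centre.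

**Step 11**
Reactants: 18 trimethylsilyl enol ether of 16
Product: 19 racemic (4S,5R)-4-(chloromethyl)-2,5-dimethoxy-4-(tert-butyldimethylsilyloxy)-3,5-bis[4-(tert-butyldimethylsilyloxy)phenyl]cyclopent-2-en-1-one
Conditions: Pd(OAc)2 (1.2 equiv), MeCN, rt to 40 °C
Reagents that add atoms: none
Why: In this Saegusa–Ito oxidation the divalent palladium enolate formed from the silyl enol ether and Pd(OAc)2 should undergo β-hydride elimination of the only β-hydrogen, the benzylic C2–H, giving the C1=C2 enone and removing the C2 centre without touching C3 or C4.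

**Step 12**
Reactants: 19 racemic (4S,5R)-4-(chloromethyl)-2,5-dimethoxy-4-(tert-butyldimethylsilyloxy)-3,5-bis[4-(tert-butyldimethylsilyloxy)phenyl]cyclopent-2-en-1-one
Product: 21 racemic (3R,4R)-4,7-bis(4-hydroxyphenyl)-4,6-dimethoxy-1-oxaspiro[2.4]hept-6-en-5-one, via C3 alkoxide 20 (not isolated)
Conditions: Bu4NF (5 equiv), THF, 0 °C to rt; pH 7 phosphate buffer
Reagents that add atoms: none
Why: Fluoride cleaves the two aryl silyl ethers and the tertiary silyl ether, and the C3 alkoxide then displaces chloride at C6 in a 3-exo-tet closure (intramolecular Williamson etherification) that keeps the C3 configuration, while retro-aldol cleavage of C3–C4 is disfavoured because that bond lies near the plane of the C5 carbonyl in the flat cyclopentenone.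

**Step 13**
Reactants: 21 racemic 4,7-bis(4-hydroxyphenyl)-4,6-dimethoxy-1-oxaspiro[2.4]hept-6-en-5-one
Product: 22 (3R,4R)-4,7-bis(4-hydroxyphenyl)-4,6-dimethoxy-1-oxaspiro[2.4]hept-6-en-5-one (CNP0504072.1)
Conditions: preparative HPLC, amylose tris(3,5-dimethylphenylcarbamate) stationary phase, hexane/2-propanol
Reagents that add atoms: none
Why: Resolution of a racemate by chromatography on a polysaccharide carbamate chiral stationary phase is general for rigid polar aromatics of this kind, and the (3R,4R) fraction is to be assigned by comparing its electronic circular dichroism with the spectrum computed for that configuration.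

**Compound list**

1 | 4-hydroxyphenylglyoxylic acid | O=C(O)C(=O)c1ccc(O)cc1 | starting material
2 | methyl 2-(4-hydroxyphenyl)-2,2-dimethoxyacetate | COC(=O)C(OC)(OC)c1ccc(O)cc1 | intermediate
3 | methyl 2-[4-(tert-butyldimethylsilyloxy)phenyl]-2,2-dimethoxyacetate | COC(=O)C(OC)(OC)c1ccc(O[Si](C)(C)C(C)(C)C)cc1 | intermediate
4 | 2-[4-(tert-butyldimethylsilyloxy)phenyl]-N,2,2-trimethoxy-N-methylacetamide | CON(C)C(=O)C(OC)(OC)c1ccc(O[Si](C)(C)C(C)(C)C)cc1 | intermediate
5 | 1-[4-(tert-butyldimethylsilyloxy)phenyl]-1,1,3-trimethoxypropan-2-one | COCC(=O)C(OC)(OC)c1ccc(O[Si](C)(C)C(C)(C)C)cc1 | intermediate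
6 | lithium (Z)-enolate of 5 | CO/C=C(\[O-])C(OC)(OC)c1ccc(O[Si](C)(C)C(C)(C)C)cc1.[Li+] | intermediate (not isolated)
7 | (Z)-1-[4-(tert-butyldimethylsilyloxy)phenyl]-1,1,3-trimethoxy-2-(trimethylsilyloxy)prop-2-ene | CO/C=C(\O[Si](C)(C)C)C(OC)(OC)c1ccc(O[Si](C)(C)C(C)(C)C)cc1 | intermediate
8 | (4-bromophenoxy)(tert-butyl)dimethylsilane | CC(C)(C)[Si](C)(C)Oc1ccc(Br)cc1 | starting material
9 | epichlorohydrin (racemic) | ClCC1CO1 | starting material
10 | [4-(tert-butyldimethylsilyloxy)phenyl]magnesium bromide | CC(C)(C)[Si](C)(C)Oc1ccc([Mg]Br)cc1 | intermediate (not isolated)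
11 | 1-[4-(tert-butyldimethylsilyloxy)phenyl]-3-chloropropan-2-ol (racemic) | OC(CCl)Cc1ccc(O[Si](C)(C)C(C)(C)C)cc1 | intermediate
12 | 1-[4-(tert-butyldimethylsilyloxy)phenyl]-3-chloropropan-2-one | O=C(CCl)Cc1ccc(O[Si](C)(C)C(C)(C)C)cc1 | intermediate
13 | (Z)-2-(tert-butyldimethylsilyloxy)-1-[4-(tert-butyldimethylsilyloxy)phenyl]-3-chloroprop-1-ene | ClC/C(O[Si](C)(C)C(C)(C)C)=C/c1ccc(O[Si](C)(C)C(C)(C)C)cc1 | intermediate
14 | 1-[4-(tert-butyldimethylsilyloxy)phenyl]-1,3-dimethoxy-2-(trimethylsilyloxy)allyl cation triflate, drawn as the C4 oxocarbenium form | CO/C=C(\O[Si](C)(C)C)C(=[O+]C)c1ccc(O[Si](C)(C)C(C)(C)C)cc1.[O-]S(=O)(=O)C(F)(F)F | intermediate (not isolated)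
15 | open-chain C3 TBS-oxocarbenium triflate carrying the C4=C5 trimethylsilyl enol ether (C1, C2 and the enol ether geometry undefined) | COC(C(c1ccc(O[Si](C)(C)C(C)(C)C)cc1)C(CCl)=[O+][Si](C)(C)C(C)(C)C)C(O[Si](C)(C)C)=C(OC)c1ccc(O[Si](C)(C)C(C)(C)C)cc1.[O-]S(=O)(=O)C(F)(F)F | intermediate (not isolated)
16 | racemic (2R,3S)-3-(chloromethyl)-2,5-dimethoxy-3-(tert-butyldimethylsilyloxy)-2,4-bis[4-(tert-butyldimethylsilyloxy)phenyl]cyclopentan-1-one; C3–OTBS cis to the C4 aryl group, CH2Cl cis to the C4 methoxy group, C1 and C2 undefined | COC1C(c2ccc(O[Si](C)(C)C(C)(C)C)cc2)[C@@](O[Si](C)(C)C(C)(C)C)(CCl)[C@](OC)(c2ccc(O[Si](C)(C)C(C)(C)C)cc2)C1=O | intermediate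
17 | lithium enolate of 16 (C5(O–)=C1(OMe)), racemic | [Li+].[O-]C1=C(OC)C(c2ccc(O[Si](C)(C)C(C)(C)C)cc2)[C@@](O[Si](C)(C)C(C)(C)C)(CCl)[C@]1(OC)c1ccc(O[Si](C)(C)C(C)(C)C)cc1 | intermediate (not isolated)
18 | trimethylsilyl enol ether of 16 (C5(OSiMe3)=C1(OMe)), racemic, C2 undefined | C[Si](C)(C)OC1=C(OC)C(c2ccc(O[Si](C)(C)C(C)(C)C)cc2)[C@@](O[Si](C)(C)C(C)(C)C)(CCl)[C@]1(OC)c1ccc(O[Si](C)(C)C(C)(C)C)cc1 | intermediate
19 | racemic (4S,5R)-4-(chloromethyl)-2,5-dimethoxy-4-(tert-butyldimethylsilyloxy)-3,5-bis[4-(tert-butyldimethylsilyloxy)phenyl]cyclopent-2-en-1-one | COC1=C(c2ccc(O[Si](C)(C)C(C)(C)C)cc2)[C@@](O[Si](C)(C)C(C)(C)C)(CCl)[C@](OC)(c2ccc(O[Si](C)(C)C(C)(C)C)cc2)C1=O | intermediate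
20 | tris(tetrabutylammonium) salt of the desilylated chlorohydrin (C3 alkoxide, two phenoxides), racemic | COC1=C(c2ccc([O-])cc2)[C@@]([O-])(CCl)[C@](OC)(c2ccc([O-])cc2)C1=O.CCCC[N+](CCCC)(CCCC)CCCC.CCCC[N+](CCCC)(CCCC)CCCC.CCCC[N+](CCCC)(CCCC)CCCC | intermediate (not isolated)
21 | racemic (3R,4R)-4,7-bis(4-hydroxyphenyl)-4,6-dimethoxy-1-oxaspiro[2.4]hept-6-en-5-one (oxirane O cis to the C4 aryl group) | COC1=C(c2ccc(O)cc2)[C@@]2(CO2)[C@](OC)(c2ccc(O)cc2)C1=O | intermediate
22 | (3R,4R)-4,7-bis(4-hydroxyphenyl)-4,6-dimethoxy-1-oxaspiro[2.4]hept-6-en-5-one, single enantiomer | COC1=C(c2ccc(O)cc2)[C@@]2(CO2)[C@](OC)(c2ccc(O)cc2)C1=O | target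

**Step count**

Total: 13 steps. Longest linear sequence: 10 steps (steps 1–5, then 9–13).

**Steps most likely to fail**

Step 9. Silicon may be lost from the C3 oxocarbenium ion before the aldol closure, which would stop the annulation at an open-chain adduct. The closure may also occur with low or reversed facial selectivity at C3 relative to C4.

Fallback (sets out from ketone 5 and chloroketone 12, returns at 16): the two bonds are made in separate operations.
- Ketone 5 is silylated with KN(SiMe3)2 and t-BuMe2SiCl to the hydrolytically robust (Z)-1-[4-(tert-butyldimethylsilyloxy)phenyl]-1,1,3-trimethoxy-2-(tert-butyldimethylsilyloxy)prop-2-ene F1.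
- Chloroketone 12 is silylated with Me3SiOTf and i-Pr2NEt to (Z)-1-[4-(tert-butyldimethylsilyloxy)phenyl]-3-chloro-2-(trimethylsilyloxy)prop-1-ene F2.
- Under Me3SiOTf catalysis at −78 °C, F1 and F2 should form only the C1–C2 bond, because the trimethylsilyl group is shed quickly from the C3 oxocarbenium ion. The product is the open-chain 1-chloro-4,6-dimethoxy-5-(tert-butyldimethylsilyloxy)-3,6-bis[4-(tert-butyldimethylsilyloxy)phenyl]hex-5-en-2-one F3.
- TiCl4 in CH2Cl2 at −78 °C then effects a separate intramolecular Mukaiyama aldol addition through a closed arrangement in which TiCl4 is held between the C3 carbonyl oxygen and the C1 methoxy group. This should give racemic 3-(chloromethyl)-3-hydroxy-2,5-dimethoxy-2,4-bis[4-(tert-butyldimethylsilyloxy)phenyl]cyclopentan-1-one F4, with diastereomers separable at this stage.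
- The tertiary alcohol of F4 is silylated with t-BuMe2SiOTf and 2,6-lutidine to return to 16.

Step 12. The hindered tertiary silyl ether may resist cleavage under conditions mild enough for the product. Once the alkoxide and phenoxides are free in the fluoride medium, retro-aldol opening of C3–C4 or opening of the new oxirane may set in.

Fallback (sets out from 19, returns at 21): all three silyl ethers are removed with HF·pyridine in THF, where no alkoxide forms and the acid-sensitive oxirane is not yet present. This should give racemic (4S,5R)-4-(chloromethyl)-4-hydroxy-3,5-bis(4-hydroxyphenyl)-2,5-dimethoxycyclopent-2-en-1-one F5. The oxirane is then closed in a separate short treatment with K2CO3 in MeOH at 0 °C to give 21.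

Step 11. Palladation of the tetrasubstituted, crowded silyl enol ether may be slow, with protodesilylation back to 16 competing. The palladium enolate may also fail to reach the syn arrangement needed for β-hydride elimination.

Fallback (sets out from 16, returns at 19, bypassing 18): the lithium enolate of 16 (LiN(SiMe3)2, THF, −78 °C) is selenenylated at C1 with PhSeCl, on the face away from the C2 aryl group. This should give 3-(chloromethyl)-2,5-dimethoxy-5-(phenylselanyl)-3-(tert-butyldimethylsilyloxy)-2,4-bis[4-(tert-butyldimethylsilyloxy)phenyl]cyclopentan-1-one F6. Oxidation with H2O2 and pyridine in CH2Cl2 at 0 °C forms the selenoxide, which should undergo syn-elimination toward the cis C2–H to give 19.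

**Further compounds**

F1 | step 9 | (Z)-1-[4-(tert-butyldimethylsilyloxy)phenyl]-1,1,3-trimethoxy-2-(tert-butyldimethylsilyloxy)prop-2-ene | CO/C=C(\O[Si](C)(C)C(C)(C)C)C(OC)(OC)c1ccc(O[Si](C)(C)C(C)(C)C)cc1
F2 | step 9 | (Z)-1-[4-(tert-butyldimethylsilyloxy)phenyl]-3-chloro-2-(trimethylsilyloxy)prop-1-ene | ClC/C(O[Si](C)(C)C)=C/c1ccc(O[Si](C)(C)C(C)(C)C)cc1
F3 | step 9 | 1-chloro-4,6-dimethoxy-5-(tert-butyldimethylsilyloxy)-3,6-bis[4-(tert-butyldimethylsilyloxy)phenyl]hex-5-en-2-one (stereochemistry undefined) | COC(c1ccc(O[Si](C)(C)C(C)(C)C)cc1)=C(O[Si](C)(C)C(C)(C)C)C(OC)C(c1ccc(O[Si](C)(C)C(C)(C)C)cc1)C(=O)CCl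
F4 | step 9 | racemic (2R,3S)-3-(chloromethyl)-3-hydroxy-2,5-dimethoxy-2,4-bis[4-(tert-butyldimethylsilyloxy)phenyl]cyclopentan-1-one | COC1C(c2ccc(O[Si](C)(C)C(C)(C)C)cc2)[C@@](O)(CCl)[C@](OC)(c2ccc(O[Si](C)(C)C(C)(C)C)cc2)C1=O
F5 | step 12 | racemic (4S,5R)-4-(chloromethyl)-4-hydroxy-3,5-bis(4-hydroxyphenyl)-2,5-dimethoxycyclopent-2-en-1-one | COC1=C(c2ccc(O)cc2)[C@@](O)(CCl)[C@](OC)(c2ccc(O)cc2)C1=O
F6 | step 11 | 3-(chloromethyl)-2,5-dimethoxy-5-(phenylselanyl)-3-(tert-butyldimethylsilyloxy)-2,4-bis[4-(tert-butyldimethylsilyloxy)phenyl]cyclopentan-1-one (racemic; C3 and C4 as in 16) | COC1([Se]c2ccccc2)C(c2ccc(O[Si](C)(C)C(C)(C)C)cc2)[C@@](O[Si](C)(C)C(C)(C)C)(CCl)[C@](OC)(c2ccc(O[Si](C)(C)C(C)(C)C)cc2)C1=O
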